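The 14-membered carbocycle fused to the isochromanone at C5 and C6 is disconnected at C8'–C9'. This bond joins the allylic CH2 of the Z C6'=C7' alkene to the carbon α to the C10' carbonyl, and C11' is quaternary, so one allyl β-keto ester can deliver both a C8' π-allyl and a single C9' enolate. The key step therefore starts from a 16-membered allyl β-keto lactone, closed beforehand as an ester by acylketene trapping: palladium(0) ionises it, CO2 is expelled and the two fragments recombine at C8'–C9', which forms the carbon ring in one operation. Reduction to 10'S and MOM removal follow.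

Key step: step 19

Remark: locants are those of the isochromanone (C1–C8a) and of the side chain (C1' on C5 to C11' on O6); the 6'Z alkene cannot come from an allylic oxidation of a neryl derivative (E-selective), so C7' and C8' are introduced by a Z-selective olefination.

Step 1
Reactants: 1 1-bromo-3,5-dimethoxybenzene; 2 (R)-propylene oxide
Product: 4 (R)-1-(3,5-dimethoxyphenyl)propan-2-ol, via (3,5-dimethoxyphenyl)magnesium bromide 3 (not isolated)
Conditions: Mg, THF, reflux; then CuI (10 mol%), 2, −30 → 0 °C; aq NH4Cl
Reagents that add atoms: magnesium, [Mg] (in intermediate 3 only)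
Why: Copper-catalysed ring opening of a terminal epoxide by an aryl Grignard reagent occurs at the unsubstituted CH2, so the stereocentre of 2 is not touched and is carried over unchanged as the future C3 (R).

Step 2
Reactants: 4 (R)-1-(3,5-dimethoxyphenyl)propan-2-ol
Product: 5 (R)-1-(2,6-dibromo-3,5-dimethoxyphenyl)propan-2-ol
Conditions: NBS (2.1 equiv), MeCN, 0 °C → rt
Reagents that add atoms: N-bromosuccinimide, O=C1CCC(=O)N1Br
Why: Electrophilic aromatic bromination of the doubly activated ring should place both bromines para to a methoxy group, that is at the two equivalent positions flanking the side chain, in preference to the position between the two methoxy groups.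

Step 3
Reactants: 5 (R)-1-(2,6-dibromo-3,5-dimethoxyphenyl)propan-2-ol
Product: 8 (R)-5-bromo-6,8-dimethoxy-3-methylisochroman-1-one, via dilithio alkoxide 6 (not isolated), via hydroxy acid 7 (not isolated)
Conditions: n-BuLi (2.1 equiv), THF, −78 °C; CO2 (g); then 2 M HCl, 40 °C
Reagents that add atoms: n-butyllithium, [Li]CCCC (lithium in intermediate 6 only); carbon dioxide, O=C=O
Why: Deprotonation of the alcohol, a single bromine–lithium exchange, carboxylation and acid-promoted lactonisation close the isochromanone, and because the two bromines are equivalent the regiochemistry is unambiguous and the second bromine remains as the C5 handle.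

Step 4
Reactants: 8 (R)-5-bromo-6,8-dimethoxy-3-methylisochroman-1-one
Product: 9 (R)-5-bromo-6,8-dihydroxy-3-methylisochroman-1-one
Conditions: BBr3 (5 equiv), CH2Cl2, −78 °C → rt
Reagents that add atoms: none
Why: Lewis-acid demethylation of aryl methyl ethers with BBr3, carried out before any alkene is present, should leave the aryl bromide and the lactone (and hence C3) intact at low temperature.

Step 5
Reactants: 9 (R)-5-bromo-6,8-dihydroxy-3-methylisochroman-1-one; 10 ethyl 2-bromoisobutyrate
Product: 11 ethyl 2-{[(3R)-5-bromo-8-hydroxy-3-methyl-1-oxoisochroman-6-yl]oxy}-2-methylpropanoate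
Conditions: K2CO3 (1.2 equiv), DMF, 60 °C
Reagents that add atoms: none
Why: Williamson-type O-alkylation of a phenoxide with a tertiary α-bromo ester: with about one equivalent of carbonate only the more acidic, non-chelated C6 phenol is ionised and alkylated, while the C8 hydroxyl stays hydrogen-bonded to the lactone carbonyl.

Step 6
Reactants: 11 ethyl 2-{[(3R)-5-bromo-8-hydroxy-3-methyl-1-oxoisochroman-6-yl]oxy}-2-methylpropanoate
Product: 12 ethyl 2-{[(3R)-5-bromo-8-(methoxymethoxy)-3-methyl-1-oxoisochroman-6-yl]oxy}-2-methylpropanoate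
Conditions: MOMCl, i-Pr2NEt, CH2Cl2, 0 → 40 °C
Reagents that add atoms: chloromethyl methyl ether, COCCl
Why: MOM protection (O-alkylation with an α-chloro ether under amine base) masks the only acidic proton of the molecule, which would otherwise quench the enolate of the key step, and leaves both esters untouched.

Step 7
Reactants: 12 ethyl 2-{[(3R)-5-bromo-8-(methoxymethoxy)-3-methyl-1-oxoisochroman-6-yl]oxy}-2-methylpropanoate
Product: 13 ethyl 2-{[(3R)-8-(methoxymethoxy)-3-methyl-1-oxo-5-(4,4,5,5-tetramethyl-1,3,2-dioxaborolan-2-yl)isochroman-6-yl]oxy}-2-methylpropanoate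
Conditions: B2pin2, Pd(OAc)2 (5 mol%), SPhos (10 mol%), KOAc, 1,4-dioxane, 90 °C
Reagents that add atoms: bis(pinacolato)diboron, CC1(C)OB(OC1(C)C)B1OC(C)(C)C(C)(C)O1
Why: Miyaura borylation: a dialkylbiarylphosphine ligand allows oxidative addition and boryl transfer at the di-ortho-substituted, electron-rich C5–Br bond, and acetate as the base spares both esters and the acetal.

Step 8
Reactants: 14 nerol
Product: 15 neryl chloride, (2Z)-1-chloro-3,7-dimethylocta-2,6-diene
Conditions: NCS, Me2S, CH2Cl2, −30 → 0 °C
Reagents that add atoms: N-chlorosuccinimide, O=C1CCC(=O)N1Cl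
Why: Corey–Kim chlorination of a primary allylic alcohol (SN2 displacement of the alkoxysulfonium group by chloride) gives the chloride without allylic transposition or loss of the 2Z geometry, which becomes C2'=C3'.

Step 9
Reactants: 15 neryl chloride
Product: 16 6,7-epoxyneryl chloride, 3-[(3Z)-5-chloro-3-methylpent-3-en-1-yl]-2,2-dimethyloxirane (racemic)
Conditions: mCPBA (1.0 equiv), NaHCO3, CH2Cl2, 0 °C
Reagents that add atoms: meta-chloroperoxybenzoic acid, O=C(OO)c1cccc(Cl)c1
Why: Prilezhaev epoxidation goes to the more electron-rich 6,7-alkene because the allylic chloride deactivates the 2,3-alkene inductively; the new stereocentre is formed racemic and is destroyed in the next step.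

Step 10
Reactants: 16 6,7-epoxyneryl chloride
Product: 18 (4Z)-6-chloro-4-methylhex-4-enal, via chloro diol 17 (not isolated)
Conditions: H5IO6 (1.1 equiv), THF/Et2O, 0 °C
Reagents that add atoms: water (from the periodic acid hydrate), O (in intermediate 17 only)
Why: Periodic acid opens the epoxide to the vicinal diol and cleaves it (Malaprade glycol cleavage) to acetone and the aldehyde, whose oxygen is the former epoxide oxygen, under nearly anhydrous conditions that spare the allylic chloride.

Step 11
Reactants: 18 (4Z)-6-chloro-4-methylhex-4-enal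
Product: 19 ethyl (2Z,6Z)-8-chloro-2,6-dimethylocta-2,6-dienoate
Conditions: (CF3CH2O)2P(O)CH(CH3)CO2Et, KHMDS, 18-crown-6, THF, −78 °C
Reagents that add atoms: ethyl 2-[bis(2,2,2-trifluoroethoxy)phosphoryl]propanoate, CCOC(=O)C(C)P(=O)(OCC(F)(F)F)OCC(F)(F)F
Why: Still–Gennari variant of the Horner–Wadsworth–Emmons olefination: the electron-poor phosphonate under dissociating conditions eliminates rapidly from the kinetic adduct and should give the (Z)-2-methyl enoate, which sets the C6'=C7' geometry.

Step 12
Reactants: 19 ethyl (2Z,6Z)-8-chloro-2,6-dimethylocta-2,6-dienoate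
Product: 20 (2Z,6Z)-8-chloro-2,6-dimethylocta-2,6-dien-1-ol
Conditions: DIBAL-H (2.2 equiv), CH2Cl2, −78 °C; Rochelle salt
Reagents that add atoms: none
Why: DIBAL-H reduces the conjugated ester in a 1,2 sense to the allylic alcohol at −78 °C, where a primary allylic chloride and both alkene geometries are retained.

Step 13
Reactants: 20 (2Z,6Z)-8-chloro-2,6-dimethylocta-2,6-dien-1-ol
Product: 21 tert-butyl{[(2Z,6Z)-8-chloro-2,6-dimethylocta-2,6-dien-1-yl]oxy}dimethylsilane
Conditions: TBSCl, Et3N, DMAP (cat.), CH2Cl2, 0 °C
Reagents that add atoms: tert-butyldimethylsilyl chloride, CC(C)(C)[Si](C)(C)Cl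
Why: Silylation of the primary alcohol with a poorly nucleophilic amine base protects the future C8' oxygen without displacing the allylic chloride.

Step 14
Reactants: 13 aryl pinacol boronate; 21 silyl-protected Z,Z allylic chloride
Product: 22 ethyl 2-{[(3R)-5-[(2Z,6Z)-8-(tert-butyldimethylsilyloxy)-3,7-dimethylocta-2,6-dien-1-yl]-8-(methoxymethoxy)-3-methyl-1-oxoisochroman-6-yl]oxy}-2-methylpropanoate
Conditions: Pd(PPh3)4 (5 mol%), CsF, THF, 60 °C
Reagents that add atoms: none
Why: Suzuki–Miyaura-type allyl–aryl coupling: Pd(0) ionises the allylic chloride to an η3-allyl complex, the aryl group is transferred from boron and reductive elimination occurs at the unsubstituted terminus C1', while Z/E equilibration would need a σ-bond to the fully substituted C3' and should therefore be slow, so the 2'Z geometry is expected to be kept.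

Step 15
Reactants: 22 coupled ethyl ester
Product: 24 2-{[(3R)-5-[(2Z,6Z)-8-(tert-butyldimethylsilyloxy)-3,7-dimethylocta-2,6-dien-1-yl]-8-(methoxymethoxy)-3-methyl-1-oxoisochroman-6-yl]oxy}-2-methylpropanoic acid, via seco hydroxy diacid 23 (not isolated)
Conditions: LiOH (5 equiv), THF/MeOH/H2O, 40 °C; then 0.5 M HCl to pH 3, 0 °C → rt
Reagents that add atoms: lithium hydroxide, [Li+].[OH-] (hydroxide oxygen)
Why: Saponification with excess hydroxide cleaves the ethyl ester and opens the lactone at the acyl carbon, and on acidification the ortho-(2-hydroxypropyl)benzoic acid relactonises spontaneously with C3 unchanged, leaving only the tertiary carboxylic acid free.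

Step 16
Reactants: 24 carboxylic acid
Product: 26 tert-butyl 4-{[(3R)-5-[(2Z,6Z)-8-(tert-butyldimethylsilyloxy)-3,7-dimethylocta-2,6-dien-1-yl]-8-(methoxymethoxy)-3-methyl-1-oxoisochroman-6-yl]oxy}-4-methyl-3-oxopentanoate, via acyl imidazolide 25 (not isolated)
Conditions: CDI (1.2 equiv), THF, rt; then HO2CCH2CO2t-Bu, MgCl2, Et3N, THF/MeCN, rt → 45 °C
Reagents that add atoms: 1,1'-carbonyldiimidazole, O=C(n1ccnc1)n1ccnc1 (imidazolyl group of intermediate 25 only); mono-tert-butyl malonate, CC(C)(C)OC(=O)CC(=O)O
Why: Masamune–Brooks chain extension: the acyl imidazolide is C-acylated by the magnesium malonate half-ester with loss of CO2, a neutral method that leaves the lactone untouched, which an ester-enolate Claisen condensation would not guarantee.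

Step 17
Reactants: 26 silyl-protected β-keto tert-butyl ester
Product: 27 tert-butyl 4-{[(3R)-5-[(2Z,6Z)-8-hydroxy-3,7-dimethylocta-2,6-dien-1-yl]-8-(methoxymethoxy)-3-methyl-1-oxoisochroman-6-yl]oxy}-4-methyl-3-oxopentanoate
Conditions: HF·pyridine, THF/pyridine, 0 °C → rt
Reagents that add atoms: none
Why: Fluoride-mediated cleavage of the primary silyl ether under buffered conditions should leave the β-keto ester, the MOM acetal and the alkenes untouched.

Step 18
Reactants: 27 hydroxy β-keto tert-butyl ester
Product: 29 16-membered macrolactone (C8' allyl ester of the C10' β-keto acid, 8-O-MOM), via acylketene 28 (not isolated)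
Conditions: toluene (1 mM, slow addition), 110 °C
Reagents that add atoms: none
Why: Thermal loss of tert-butanol from the β-keto tert-butyl ester gives an acylketene that is trapped by the tethered primary allylic alcohol under high dilution (acylketene macrolactonisation), closing the 16-membered ring at the acyl carbon without touching either alkene.

Step 19
Reactants: 29 16-membered allyl β-keto macrolactone
Product: 30 8-O-MOM 10'-oxo 14-membered macrocycle (10'-dehydrochrysomutanin MOM ether)
Conditions: Pd2(dba)3 (5 mol%), PPh3 (25 mol%), toluene (2 mM), rt → 40 °C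
Reagents that add atoms: none
Why: Pd(0) adds oxidatively to the allylic C8'–O bond to give an η3-allyl palladium β-keto carboxylate, which loses CO2 to a palladium enolate that can only be the C9'=C10' enolate because C11' bears no hydrogen, and C-allylation at C8' then forms the C8'–C9' bond and returns Pd(0). The closest known reaction type is the Tsuji–Saegusa decarboxylative allylation of allyl β-keto esters (a palladium-catalysed Carroll-type process), run here inside a macrocycle so that it contracts the ring. The 14-membered ring closes by recombination of the enolate carbon with the unsubstituted terminus of the allyl unit to which it stays tethered through the arene, the alkene remaining endocyclic and two ring atoms leaving as CO2. No stereocentre is created. The step needs attack at C8' and not at C6' (which would give a 12-membered ring with an exocyclic isopropenyl group), retention of the Z C6'=C7' geometry and intramolecular collapse: the primary terminus is favoured sterically, Z/E equilibration would require a σ-bond to the secondary carbon C6' and should be slower than collapse of the tethered ion pair in a non-polar solvent, high dilution suppresses crossover, and the MOM ether removes the only acidic proton that could quench the enolate.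

Step 20
Reactants: 30 8-O-MOM 10'-oxo macrocycle
Product: 31 8-O-MOM chrysomutanin (10'S alcohol)
Conditions: (R)-2-methyl-CBS-oxazaborolidine (0.5 equiv), catecholborane (2 equiv), toluene, −78 → −40 °C; MeOH
Reagents that add atoms: none
Why: Corey–Bakshi–Shibata reduction: the (R)-oxazaborolidine binds the ketone with the bulky quaternary C11' side as the large group and the C9' methylene as the small one and delivers hydride to the face that gives the 10'S alcohol, while catecholborane at low temperature leaves the alkenes and the lactone unreduced.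

Step 21
Reactants: 31 8-O-MOM chrysomutanin
Product: 32 chrysomutanin
Conditions: HCl (1.25 M in MeOH, 5 equiv), THF, 0 °C → rt
Reagents that add atoms: none
Why: Acid-catalysed acetal cleavage (MOM removal) is unusually easy for a phenol peri to a carbonyl group, so conditions mild enough for the trisubstituted alkenes, the tertiary aryl ether and both stereocentres should suffice.

Compound list
1 | 1-bromo-3,5-dimethoxybenzene | COc1cc(Br)cc(OC)c1 | starting material
2 | (R)-propylene oxide | C[C@@H]1CO1 | starting material
3 | (3,5-dimethoxyphenyl)magnesium bromide | COc1cc([Mg]Br)cc(OC)c1 | intermediate (not isolated)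
4 | (R)-1-(3,5-dimethoxyphenyl)propan-2-ol | COc1cc(C[C@@H](C)O)cc(OC)c1 | intermediate
5 | (R)-1-(2,6-dibromo-3,5-dimethoxyphenyl)propan-2-ol | COc1cc(OC)c(Br)c(C[C@@H](C)O)c1Br | intermediate
6 | lithium (2R)-1-(2-bromo-6-lithio-3,5-dimethoxyphenyl)propan-2-olate | COc1cc(OC)c([Li])c(C[C@@H](C)O[Li])c1Br | intermediate (not isolated)
7 | 3-bromo-2-[(2R)-2-hydroxypropyl]-4,6-dimethoxybenzoic acid | COc1cc(OC)c(C(=O)O)c(C[C@@H](C)O)c1Br | intermediate (not isolated)
8 | (R)-5-bromo-6,8-dimethoxy-3-methylisochroman-1-one | COc1cc(OC)c2c(c1Br)C[C@@H](C)OC2=O | intermediate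
9 | (R)-5-bromo-6,8-dihydroxy-3-methylisochroman-1-one | Oc1cc(O)c2c(c1Br)C[C@@H](C)OC2=O | intermediate
10 | ethyl 2-bromoisobutyrate | CCOC(=O)C(C)(C)Br | starting material
11 | ethyl 2-{[(3R)-5-bromo-8-hydroxy-3-methyl-1-oxoisochroman-6-yl]oxy}-2-methylpropanoate | CCOC(=O)C(C)(C)Oc1cc(O)c2c(c1Br)C[C@@H](C)OC2=O | intermediate
12 | ethyl 2-{[(3R)-5-bromo-8-(methoxymethoxy)-3-methyl-1-oxoisochroman-6-yl]oxy}-2-methylpropanoate | CCOC(=O)C(C)(C)Oc1cc(OCOC)c2c(c1Br)C[C@@H](C)OC2=O | intermediate
13 | ethyl 2-{[(3R)-8-(methoxymethoxy)-3-methyl-1-oxo-5-(4,4,5,5-tetramethyl-1,3,2-dioxaborolan-2-yl)isochroman-6-yl]oxy}-2-methylpropanoate | CCOC(=O)C(C)(C)Oc1cc(OCOC)c2c(c1B1OC(C)(C)C(C)(C)O1)C[C@@H](C)OC2=O | intermediate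
14 | nerol | CC(C)=CCC/C(C)=C\CO | starting material
15 | neryl chloride | CC(C)=CCC/C(C)=C\CCl | intermediate
16 | 6,7-epoxyneryl chloride (racemic at the epoxide) | CC1(C)OC1CC/C(C)=C\CCl | intermediate
17 | (6Z)-8-chloro-2,6-dimethyloct-6-ene-2,3-diol (racemic) | CC(C)(O)C(O)CC/C(C)=C\CCl | intermediate (not isolated)
18 | (4Z)-6-chloro-4-methylhex-4-enal | O=CCC/C(C)=C\CCl | intermediate
19 | ethyl (2Z,6Z)-8-chloro-2,6-dimethylocta-2,6-dienoate | CCOC(=O)/C(C)=C\CC/C(C)=C\CCl | intermediate
20 | (2Z,6Z)-8-chloro-2,6-dimethylocta-2,6-dien-1-ol | OC/C(C)=C\CC/C(C)=C\CCl | intermediate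
21 | tert-butyl{[(2Z,6Z)-8-chloro-2,6-dimethylocta-2,6-dien-1-yl]oxy}dimethylsilane | CC(C)(C)[Si](C)(C)OC/C(C)=C\CC/C(C)=C\CCl | intermediate
22 | ethyl 2-{[(3R)-5-[(2Z,6Z)-8-(tert-butyldimethylsilyloxy)-3,7-dimethylocta-2,6-dien-1-yl]-8-(methoxymethoxy)-3-methyl-1-oxoisochroman-6-yl]oxy}-2-methylpropanoate | CCOC(=O)C(C)(C)Oc1cc(OCOC)c2c(c1C/C=C(C)\CC/C=C(C)\CO[Si](C)(C)C(C)(C)C)C[C@@H](C)OC2=O | intermediate
23 | seco hydroxy diacid: 2-[(2R)-2-hydroxypropyl]-4-[(2-carboxypropan-2-yl)oxy]-6-(methoxymethoxy)-3-[(2Z,6Z)-8-(tert-butyldimethylsilyloxy)-3,7-dimethylocta-2,6-dien-1-yl]benzoic acid | CC(C)(Oc1cc(OCOC)c(C(=O)O)c(C[C@@H](C)O)c1C/C=C(C)\CC/C=C(C)\CO[Si](C)(C)C(C)(C)C)C(=O)O | intermediate (not isolated)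
24 | 2-{[(3R)-5-[(2Z,6Z)-8-(tert-butyldimethylsilyloxy)-3,7-dimethylocta-2,6-dien-1-yl]-8-(methoxymethoxy)-3-methyl-1-oxoisochroman-6-yl]oxy}-2-methylpropanoic acid | CC(C)(Oc1cc(OCOC)c2c(c1C/C=C(C)\CC/C=C(C)\CO[Si](C)(C)C(C)(C)C)C[C@@H](C)OC2=O)C(=O)O | intermediate
25 | acyl imidazolide of acid 24 | CC(C)(Oc1cc(OCOC)c2c(c1C/C=C(C)\CC/C=C(C)\CO[Si](C)(C)C(C)(C)C)C[C@@H](C)OC2=O)C(=O)n1ccnc1 | intermediate (not isolated)
26 | tert-butyl 4-{[(3R)-5-[(2Z,6Z)-8-(tert-butyldimethylsilyloxy)-3,7-dimethylocta-2,6-dien-1-yl]-8-(methoxymethoxy)-3-methyl-1-oxoisochroman-6-yl]oxy}-4-methyl-3-oxopentanoate | CC(C)(C)OC(=O)CC(=O)C(C)(C)Oc1cc(OCOC)c2c(c1C/C=C(C)\CC/C=C(C)\CO[Si](C)(C)C(C)(C)C)C[C@@H](C)OC2=O | intermediate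
27 | tert-butyl 4-{[(3R)-5-[(2Z,6Z)-8-hydroxy-3,7-dimethylocta-2,6-dien-1-yl]-8-(methoxymethoxy)-3-methyl-1-oxoisochroman-6-yl]oxy}-4-methyl-3-oxopentanoate | CC(C)(C)OC(=O)CC(=O)C(C)(C)Oc1cc(OCOC)c2c(c1C/C=C(C)\CC/C=C(C)\CO)C[C@@H](C)OC2=O | intermediate
28 | acylketene derived from 27 (C10' ketone, ketene in place of the ester) | O=C=CC(=O)C(C)(C)Oc1cc(OCOC)c2c(c1C/C=C(C)\CC/C=C(C)\CO)C[C@@H](C)OC2=O | intermediate (not isolated)
29 | 16-membered macrolactone, C8' allyl ester of the C10' β-keto acid, 8-O-MOM, 2'Z,6'Z, 3R | C/C1=C/Cc2c(cc(OCOC)c3c2C[C@@H](C)OC3=O)OC(C)(C)C(=O)CC(=O)OC/C(C)=C\CC1 | intermediate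
30 | 8-O-MOM 10'-oxo 14-membered macrocycle (10'-dehydrochrysomutanin MOM ether), 2'Z,6'Z, 3R | C/C1=C/Cc2c(cc(OCOC)c3c2C[C@@H](C)OC3=O)OC(C)(C)C(=O)CC/C(C)=C\CC1 | intermediate
31 | 8-O-MOM chrysomutanin (3R,10'S) | C/C1=C/Cc2c(cc(OCOC)c3c2C[C@@H](C)OC3=O)OC(C)(C)[C@@H](O)CC/C(C)=C\CC1 | intermediate
32 | chrysomutanin (3R,10'S,2'Z,6'Z) | C/C1=C/Cc2c(cc(O)c3c2C[C@@H](C)OC3=O)OC(C)(C)[C@@H](O)CC/C(C)=C\CC1 | target

Total step count: 21. Longest linear sequence: 15 steps (steps 1–7, then 14–21); the side-chain branch (steps 8–13) joins at step 14.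

Steps most likely to fail

Step 19 (key step). After ionisation the allyl palladium unit may lose a β-hydrogen (diene formation with protonation of the enolate). It may also equilibrate to the syn form before the C–C bond is made, which would lose the C6'=C7' geometry, or exchange partners between ion pairs and oligomerise. The fallback avoids any π-allyl intermediate and sets out from hydroxy β-keto ester 27. Its primary allylic alcohol is converted with MsCl, LiCl and 2,4,6-collidine in DMF at 0 °C into the allylic chloride F1. Slow addition of F1 to Cs2CO3 in MeCN at high dilution should close the 14-membered ring by intramolecular SN2 C-alkylation of the β-keto ester at C9', giving the 9'-tert-butoxycarbonyl ketone F2 (C9' epimers, of no consequence). Heating F2 in wet DMSO at about 130 °C should remove the tert-butyl ester through the acylketene and its hydration, with loss of CO2, and brings the route back at ketone 30.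

Step 14. Aryl transfer from the di-ortho-substituted boronate to palladium may be slower than protodeboronation, or slower than β-hydride loss and syn/anti equilibration of the allyl palladium intermediate, which would cost material or the 2'Z geometry. The fallback reverses the polarity (aryl electrophile, allyl nucleophile) and sets out from chloride 21. Treatment with Bu3SnLi in THF at −78 °C should give the allylstannane F3 by SN2 displacement. F3 is then joined to aryl bromide 12 in a Stille coupling (Pd2(dba)3, P(t-Bu)3, CsF, dioxane, 80 °C), which brings the route back at 22.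

Step 20. The conformation of the macrocycle may override catalyst control and give poor facial selectivity, or the hindered ketone may be reduced too slowly. The fallback replaces reagent control by separation and recycling and sets out from ketone 30. Reduction with NaBH4 in MeOH at 0 °C should give both C10' epimers, which are diastereomers because of C3 and should be separable by chromatography. The 10'S epimer is 31, where the route is rejoined; the 10'R epimer F4 is oxidised back to 30 with Dess–Martin periodinane and recycled.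

Further compounds
F1 | step 19 | tert-butyl 4-{[(3R)-5-[(2Z,6Z)-8-chloro-3,7-dimethylocta-2,6-dien-1-yl]-8-(methoxymethoxy)-3-methyl-1-oxoisochroman-6-yl]oxy}-4-methyl-3-oxopentanoate | CC(C)(C)OC(=O)CC(=O)C(C)(C)Oc1cc(OCOC)c2c(c1C/C=C(C)\CC/C=C(C)\CCl)C[C@@H](C)OC2=O
F2 | step 19 | 8-O-MOM 10'-oxo 14-membered macrocycle carrying a tert-butoxycarbonyl group at C9' (C9' epimers) | C/C1=C/Cc2c(cc(OCOC)c3c2C[C@@H](C)OC3=O)OC(C)(C)C(=O)C(C(=O)OC(C)(C)C)C/C(C)=C\CC1
F3 | step 14 | tributyl[(2Z,6Z)-8-(tert-butyldimethylsilyloxy)-3,7-dimethylocta-2,6-dien-1-yl]stannane | CCCC[Sn](CCCC)(CCCC)C/C=C(C)\CC/C=C(C)\CO[Si](C)(C)C(C)(C)C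
F4 | step 20 | 8-O-MOM 10'-epi-chrysomutanin (3R,10'R alcohol) | C/C1=C/Cc2c(cc(OCOC)c3c2C[C@@H](C)OC3=O)OC(C)(C)[C@H](O)CC/C(C)=C\CC1
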